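Of the 10 mM of starting material charged in each set-up, the question is how much ends as target, so I build the flask up one process at a time.

| flask | starting material | enzyme | impurity | remark | time |
|---|---|---|---|---|---|
| north-east | 10 mM | 5 µM | 1 µM | run made earlier |  |
| north-west | 6.7 mM | 5 µM | 1 µM | run made earlier |  |
| west | 15 mM | 5 µM | 1 µM | run made earlier |  |
| south-east | 10 mM | 10 µM | 1 µM | run made earlier |  |
| blue | 10 mM (fed, over 24.0 min) | 5.0 µM | 1.0 µM | all but starting material at the start; starting material goes in evenly over 24.0 min, the run ends at 30 min | 30 min |
| amber | 10 mM | 5.0 µM | 1.0 µM | everything together in a closed stirred flask, run for 30 min | 30 min |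
| red | 10 mM | 5.0 µM | 1.0 µM | one stirred flow tank at steady state, fed with the mixture as stated, mean residence time 30 min |  |
| green | 10 mM | 5.0 µM | 1.0 µM | a tube with plug flow, the mixed feed as stated, residence time 30 min | 30 min |

| run | time / min | target / % |
|---|---|---|
| north-east | 2.50 | 50.9 |
| north-east | 5.00 | 82.8 |
| north-east | 8.00 | 85.7 |
| north-east | 10.0 | 84.7 |
| north-east | 12.0 | 84.6 |
| north-east | 15.0 | 84.8 |
| north-east | 20.0 | 85.0 |
| north-west | 2.50 | 70.3 |
| north-west | 4.00 | 89.5 |
| north-west | 6.00 | 91.9 |
| north-west | 8.00 | 92.0 |
| north-west | 12.0 | 91.8 |
| north-west | 20.0 | 92.0 |
| north-west | 30.0 | 91.2 |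
| west | 2.50 | 34.4 |
| west | 4.00 | 51.1 |
| west | 6.00 | 70.3 |
| west | 8.00 | 74.5 |
| west | 12.0 | 74.8 |
| west | 20.0 | 74.5 |
| west | 30.0 | 74.7 |
| south-east | 2.50 | 91.5 |
| south-east | 8.00 | 92.7 |
| south-east | 15.0 | 92.6 |
| south-east | 20.0 | 92.4 |
| south-east | 30.0 | 92.9 |

(scatter of a reading: 0.3 percentage points)

- the stated concentrations are those of everything mixed, before any reaction; amounts are the same in each set-up
- what was read earlier has a scatter of 0.3 percentage points, one standard deviation
- the feed brings no volume worth counting
- the earlier runs were made in a closed, stirred flask

1. the set-up with the highest amount of target at the outlet or at the end, in percent of the starting material put in ("none" if the first two lie within 2 percentage points) (blue / amber / red / green / none)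
2. amount of target at the outlet or at the end, in percent of the starting material put in, blue
3. amount of target at the outlet or at the end, in percent of the starting material put in, amber
4. amount of target at the outlet or at the end, in percent of the starting material put in, red
5. amount of target at the outlet or at the end, in percent of the starting material put in, green

I start with the main step, in which the enzyme turns starting material into target. The north-east run makes 2.04 mM min⁻¹ over its first 2.50 min, and at that rate the charge lasts about 4.90 min.

Next comes the loss. That run levels off at 85.0%, so 15.0% of the charge goes elsewhere. In the west run, target comes more slowly as it builds, 1.67 mM min⁻¹ against 2.06 mM min⁻¹ at first. I therefore read the side step as taking starting material together with target, one of each. I call s the side rate, a pseudo-first-order constant: the rate at which starting material is lost with target at the full 10 mM. For a steady making rate V in a closed flask, the lost share is s times the charge over 3V, which gives s = 0.0916 min⁻¹. But V was read net of the side step, which by this s has already taken 0.385 mM by 2.50 min. Putting that back gives V = 2.19 mM min⁻¹ and s = 0.0986 min⁻¹, the side rate.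

The forecast gives blue 99.5%, amber 85%, red 98.8%, green 85% and best none, on the ground that “Keeping starting material low removes the side reaction.”

Last comes the vessel, and here I differ for blue and red. I keep the forecast's 0.100 mM of starting material, but with s it still costs yield. Red holds target near the charge for 30 min, so it loses 5.91% to the side step and 1.00% unconverted, leaving about 93.1%. Blue's target climbs through the feed, averaging half the charge, so it loses 2.37% and leaves about 97.6%. That puts blue ahead by 4.5 percentage points, more than the margin.

The flasks give blue 94.9%, amber 85.1%, red 89.6% and green 85.1%, so the best is blue.

    starting material + enzyme → target + enzyme, rate k1*[starting material]*[enzyme]/(1 + ([starting material]/Km1)) (1.10 mM, k = 9700 M⁻¹ s⁻¹)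
    enzyme + impurity → spent catalyst (k = 92000 M⁻¹ s⁻¹)
    starting material + target → side product (k = 0.180 M⁻¹ s⁻¹)

Reckoned back through s, with the shortfall counted as side loss plus unconverted starting material, as in my estimate, red's shortfall corresponds to about 0.150 mM of starting material held in the tank, so that level is the thing to watch there. The same s serves a closed flask like amber charged with 8.50 µM of enzyme. Scaling V with the enzyme charge gives a lost share of 8.82%, hence about 91.2% of target. That flask gives 91.2%.

(The data were computed for an exercise; scatter was added.)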